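**Retrosynthetic overview**
- Key bond: the C15–O acetate bond, made last by anti-Markovnikov hydroacetoxylation of a C14=C15 vinyl group (new copper hydride method). Carrying the oxygen as a vinyl group lets all earlier steps run without protecting groups.
- C4 methyl: late enolate methylation of the cis-decalin ester, steered by the axial C10 methyl. C8 methylidene: Wittig reaction on the C8 ketone.
- C10 methyl: conjugate addition to a tetrasubstituted enone, which sets the cis ring fusion; C9 is set by protonation.
- Ring B is closed second, by Mukaiyama–Michael/aldol (Robinson) annulation of a ring A silyl enol ether with a vinyl ketone that carries C9 and C11–C16 from (S)-β-citronellene.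
- Ring A is bought as methyl 3-oxocyclohex-1-ene-1-carboxylate; an asymmetric copper hydride 1,4-reduction sets the absolute configuration, which is relayed C4 → C5 → C10 → C9 → C4.

Assumption: the SMILES is taken literally, so H5 is cis to the C10 methyl (cis-fused decalin, the C5 epimer of methyl 15-acetoxyimbricatolate); atoms are referred to by labdane numbering (C4 bears the ester, C5/C10 are the ring-fusion carbons, C8 carries the methylidene, C9 the side chain, C13 the side-chain methyl).

**Step 1**
Reactants: 1 (S)-3,7-dimethylocta-1,6-diene ((S)-β-citronellene)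
Product: 3 (S)-4-methylhex-5-en-1-ol, via (S)-4-methylhex-5-enal 2 (not isolated)
Conditions: O3 (1.0 equiv, Sudan Red 7B end point), CH2Cl2/MeOH, −78 °C; then NaBH4, 0 °C
Reagents that add atoms: ozone, [O-][O+]=O
Why: Ozonolysis with reductive work-up, in which ozone cleaves the electron-rich trisubstituted alkene far faster than the vinyl group, so one equivalent removes only the isopropylidene end and the C13 stereocentre is carried through unchanged.

**Step 2**
Reactants: 3 (S)-4-methylhex-5-en-1-ol
Product: 4 (S)-6-bromo-3-methylhex-1-ene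
Conditions: CBr4, PPh3, CH2Cl2, 0 °C
Reagents that add atoms: tetrabromomethane, BrC(Br)(Br)Br
Why: Appel reaction (SN2 displacement at a primary carbinol under neutral conditions), with no stereocentre involved.

**Step 3**
Reactants: 4 (S)-6-bromo-3-methylhex-1-ene; 5 3-chloropropanoyl chloride
Product: 8 (S)-7-methylnona-1,8-dien-3-one, via alkylmagnesium bromide 6 (not isolated), via chloroketone 7 (not isolated)
Conditions: Mg, THF, rt; then added to 5, CuI (5 mol %), THF, −78 °C; then Et3N, rt
Reagents that add atoms: none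
Why: Copper-catalysed acylation of a Grignard reagent by an acid chloride stops at the ketone at −78 °C, and E1cB loss of HCl with Et3N unmasks the vinyl ketone just before use; the stereocentre is remote and untouched.

**Step 4**
Reactants: 9 methyl 3-oxocyclohex-1-ene-1-carboxylate
Product: 10 methyl (S)-3-{[dimethyl(phenyl)silyl]oxy}cyclohex-2-ene-1-carboxylate
Conditions: Cu(OAc)2 (3 mol %), (S)-DTBM-SEGPHOS (3.3 mol %), PhMe2SiH (1.2 equiv), PhMe, 0 °C
Reagents that add atoms: dimethylphenylsilane, C[SiH](C)c1ccccc1
Why: Asymmetric copper hydride 1,4-hydrosilylation (conjugate reduction) of a β-substituted cyclohexenone, in which hydride goes to the ester-bearing carbon β to the ketone on the face chosen by the ligand to set (S) at C4, and the enol ether is formed only toward C5 (if the sense of induction proves opposite, the (R)-ligand is used).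

**Step 5**
Reactants: 10 methyl (S)-3-{[dimethyl(phenyl)silyl]oxy}cyclohex-2-ene-1-carboxylate; 8 (S)-7-methylnona-1,8-dien-3-one
Product: 12 methyl (1S,2R)-2-[(7S)-7-methyl-3-oxonon-8-en-1-yl]-3-oxocyclohexane-1-carboxylate, via silyl enol ether 11 (not isolated)
Conditions: Sc(OTf)3 (10 mol %), CH2Cl2, −78 °C; then 1 M HCl, THF, 0 °C
Reagents that add atoms: none
Why: Mukaiyama–Michael addition in which the activated enone approaches C5 anti to the neighbouring ester, giving the 2,3-trans product (also the thermodynamic arrangement) and so setting C5 from C4.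

**Step 6**
Reactants: 12 methyl (1S,2R)-2-[(7S)-7-methyl-3-oxonon-8-en-1-yl]-3-oxocyclohexane-1-carboxylate
Product: 13 methyl (1S,8aR)-5-[(3S)-3-methylpent-4-en-1-yl]-6-oxo-1,2,3,4,6,7,8,8a-octahydronaphthalene-1-carboxylate
Conditions: pyrrolidine (0.3 equiv), AcOH (0.3 equiv), PhMe, 80 °C
Reagents that add atoms: none
Why: Intramolecular aldol condensation (second half of a Robinson annulation) under enamine catalysis closes ring B between C9 and C10; the ester-bearing C4 does not epimerise under these mild conditions and holds the epimerisable C5 in the favoured trans arrangement, so no stereochemical information is lost.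

**Step 7**
Reactants: 13 methyl (1S,8aR)-5-[(3S)-3-methylpent-4-en-1-yl]-6-oxo-1,2,3,4,6,7,8,8a-octahydronaphthalene-1-carboxylate
Product: 15 methyl (1S,4aS,5R,8aR)-4a-methyl-5-[(3S)-3-methylpent-4-en-1-yl]-6-oxodecahydronaphthalene-1-carboxylate, via trimethylsilyl enol ether 14 (not isolated)
Conditions: MeMgBr (2 equiv), CuBr·SMe2 (10 mol %), TMSCl (2.5 equiv), HMPA (2.5 equiv), THF, −78 to −30 °C; then 1 M HCl, THF, 0 °C
Reagents that add atoms: methylmagnesium bromide, C[Mg]Br
Why: Copper-catalysed conjugate addition accelerated by TMSCl/HMPA, in which methyl adds axially to C10 on the face of H5 to give the cis-fused decalin (as for cuprate additions to octalones bearing a ring-fusion hydrogen), and hydrolysis of the enol ether protonates C9 to the favoured ketone with the side chain equatorial and cis to the new methyl.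

**Step 8**
Reactants: 15 methyl (1S,4aS,5R,8aR)-4a-methyl-5-[(3S)-3-methylpent-4-en-1-yl]-6-oxodecahydronaphthalene-1-carboxylate
Product: 16 methyl (1S,4aS,5S,8aR)-4a-methyl-6-methylidene-5-[(3S)-3-methylpent-4-en-1-yl]decahydronaphthalene-1-carboxylate
Conditions: Ph3PCH3Br (3 equiv), KOtBu (2.8 equiv), PhMe, 80 °C
Reagents that add atoms: methyltriphenylphosphonium bromide, C[P+](c1ccccc1)(c1ccccc1)c1ccccc1.[Br-]
Why: Wittig methylenation of the hindered C8 ketone; C9 already has its favoured configuration, and any base-induced epimerisation at C4 (α to the ester) does not matter because C4 is made planar in the next step.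

**Step 9**
Reactants: 16 methyl (1S,4aS,5S,8aR)-4a-methyl-6-methylidene-5-[(3S)-3-methylpent-4-en-1-yl]decahydronaphthalene-1-carboxylate
Product: 18 methyl (1S,4aR,5S,8aS)-1,4a-dimethyl-6-methylidene-5-[(3S)-3-methylpent-4-en-1-yl]decahydronaphthalene-1-carboxylate, via lithium enolate 17 (not isolated)
Conditions: LiN(iPr)2 (1.3 equiv), THF, −78 °C; then MeI (3 equiv), DMPU, −78 to −20 °C
Reagents that add atoms: iodomethane, CI
Why: Ester enolate alkylation in which allylic 1,3-strain between the exocyclic enolate and C6 puts the cis-decalin in the conformer with the C10 methyl axial over the β face of C4, so iodomethane enters from the α face (equatorial attack, as in podocarpate-type C4 alkylations) to give the 4α-methyl, 4β-ester quaternary centre.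

**Step 10**
Reactants: 18 methyl (1S,4aR,5S,8aS)-1,4a-dimethyl-6-methylidene-5-[(3S)-3-methylpent-4-en-1-yl]decahydronaphthalene-1-carboxylate
Product: 19 methyl (1S,4aR,5S,8aS)-5-[(3S)-5-acetoxy-3-methylpentyl]-1,4a-dimethyl-6-methylidenedecahydronaphthalene-1-carboxylate
Conditions: Cu(OAc)2 (5 mol %), racemic DTBM-SEGPHOS (6 mol %), (MeO)2MeSiH (2 equiv), tert-butyl peracetate (1.5 equiv, added over 6 h), THF, 40 °C
Reagents that add atoms: tert-butyl peracetate, CC(=O)OOC(C)(C)C
Why: Proposed new method: copper hydride-catalysed anti-Markovnikov hydroacetoxylation, in which the ligated monovalent copper hydride inserts the monosubstituted C14=C15 alkene to give the primary alkylcopper (no chain walking, so C13 is untouched, and the hindered 1,1-disubstituted exocyclic alkene inserts far more slowly), O–O oxidative addition of the perester gives an alkyl trivalent copper acetate tert-butoxide that reductively eliminates the C15–OAc bond, and the copper tert-butoxide is returned to the hydride by the silane; the closest known reactions are the copper hydride anti-Markovnikov hydroamination of terminal alkenes with O-benzoylhydroxylamines and carboxylate transfer from trivalent copper in Kharasch–Sosnovsky acyloxylation.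

**Compound list**
1 | (S)-3,7-dimethylocta-1,6-diene ((S)-β-citronellene) | CC(C)=CCC[C@H](C)C=C | starting material
2 | (S)-4-methylhex-5-enal | O=CCC[C@H](C)C=C | intermediate
3 | (S)-4-methylhex-5-en-1-ol | OCCC[C@H](C)C=C | intermediate
4 | (S)-6-bromo-3-methylhex-1-ene | BrCCC[C@H](C)C=C | intermediate
5 | 3-chloropropanoyl chloride | ClCCC(Cl)=O | starting material
6 | [(4S)-4-methylhex-5-en-1-yl]magnesium bromide | Br[Mg]CCC[C@H](C)C=C | intermediate
7 | (S)-1-chloro-7-methylnon-8-en-3-one | ClCCC(=O)CCC[C@H](C)C=C | intermediate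
8 | (S)-7-methylnona-1,8-dien-3-one | C=CC(=O)CCC[C@H](C)C=C | intermediate
9 | methyl 3-oxocyclohex-1-ene-1-carboxylate | COC(=O)C1=CC(=O)CCC1 | starting material
10 | methyl (S)-3-{[dimethyl(phenyl)silyl]oxy}cyclohex-2-ene-1-carboxylate | COC(=O)[C@H]1CCCC(O[Si](C)(C)c2ccccc2)=C1 | intermediate
11 | methyl (1S,2R)-2-[(2Z,7S)-3-{[dimethyl(phenyl)silyl]oxy}-7-methylnona-2,8-dien-1-yl]-3-oxocyclohexane-1-carboxylate | O=C1CCC[C@H](C(=O)OC)[C@H]1C/C=C(\O[Si](C)(C)c1ccccc1)CCC[C@H](C)C=C | intermediate
12 | methyl (1S,2R)-2-[(7S)-7-methyl-3-oxonon-8-en-1-yl]-3-oxocyclohexane-1-carboxylate | O=C1CCC[C@H](C(=O)OC)[C@H]1CCC(=O)CCC[C@H](C)C=C | intermediate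
13 | methyl (1S,8aR)-5-[(3S)-3-methylpent-4-en-1-yl]-6-oxo-1,2,3,4,6,7,8,8a-octahydronaphthalene-1-carboxylate | O=C1CC[C@H]2C(=C1CC[C@H](C)C=C)CCC[C@@H]2C(=O)OC | intermediate
14 | methyl (1S,4aS,8aR)-4a-methyl-5-[(3S)-3-methylpent-4-en-1-yl]-6-(trimethylsilyloxy)-1,2,3,4,4a,7,8,8a-octahydronaphthalene-1-carboxylate | C[Si](C)(C)OC=1CC[C@H]2[C@](C)(CCC[C@@H]2C(=O)OC)C=1CC[C@H](C)C=C | intermediate
15 | methyl (1S,4aS,5R,8aR)-4a-methyl-5-[(3S)-3-methylpent-4-en-1-yl]-6-oxodecahydronaphthalene-1-carboxylate (cis-fused) | O=C1CC[C@H]2[C@](C)(CCC[C@@H]2C(=O)OC)[C@H]1CC[C@H](C)C=C | intermediate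
16 | methyl (1S,4aS,5S,8aR)-4a-methyl-6-methylidene-5-[(3S)-3-methylpent-4-en-1-yl]decahydronaphthalene-1-carboxylate | C=C1CC[C@H]2[C@](C)(CCC[C@@H]2C(=O)OC)[C@H]1CC[C@H](C)C=C | intermediate
17 | lithium ester enolate of 16 (C-1 planar, enolate geometry undefined, other centres as in 16) | C=C1CC[C@H]2[C@](C)(CCCC2=C(O[Li])OC)[C@H]1CC[C@H](C)C=C | intermediate
18 | methyl (1S,4aR,5S,8aS)-1,4a-dimethyl-6-methylidene-5-[(3S)-3-methylpent-4-en-1-yl]decahydronaphthalene-1-carboxylate | C=C1CC[C@H]2[C@](C)(CCC[C@]2(C)C(=O)OC)[C@H]1CC[C@H](C)C=C | intermediate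
19 | methyl (1S,4aR,5S,8aS)-5-[(3S)-5-acetoxy-3-methylpentyl]-1,4a-dimethyl-6-methylidenedecahydronaphthalene-1-carboxylate | C=C1CC[C@H]2[C@](C)(CCC[C@]2(C)C(=O)OC)[C@H]1CC[C@H](C)CCOC(C)=O | target

**Step count**
Total steps: 10. Longest linear sequence: 9 steps (1 → 3 → 4 → 8 → 12 → 13 → 15 → 16 → 18 → 19); step 4 is the only step off this line.

**Three steps most likely to fail**

Step 4. An asymmetric copper hydride 1,4-reduction has not been shown on an enone that also carries a β-ester, so regioselectivity (hydride β to the ketone rather than β to the ester) and enantioselectivity are uncertain. The fallback installs the C4 quaternary centre first by known catalytic asymmetric conjugate addition and so also avoids step 9. It sets out from 9: Me2Zn with (CuOTf)2·C6H6 and a chiral sulfonate-bearing N-heterocyclic carbene ligand, then TMSOTf, gives methyl (S)-1-methyl-3-(trimethylsilyloxy)cyclohex-2-ene-1-carboxylate F1. Mukaiyama–Michael addition of F1 to 8 (Sc(OTf)3, then 1 M HCl) gives methyl (1S,2R)-1-methyl-2-[(7S)-7-methyl-3-oxonon-8-en-1-yl]-3-oxocyclohexane-1-carboxylate F2; the C5 epimer is expected as a minor product and is removed by chromatography. Pyrrolidine/AcOH closes ring B to methyl (1S,8aS)-1-methyl-5-[(3S)-3-methylpent-4-en-1-yl]-6-oxo-1,2,3,4,6,7,8,8a-octahydronaphthalene-1-carboxylate F3. Conjugate methylation as in step 7 gives methyl (1S,4aS,5R,8aS)-1,4a-dimethyl-5-[(3S)-3-methylpent-4-en-1-yl]-6-oxodecahydronaphthalene-1-carboxylate F4. Wittig methylenation as in step 8 brings the material back to the route at 18.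

Step 7. The tetrasubstituted enone may not accept a methyl nucleophile. The fallback builds the angular methyl through a cyclopropane instead; it sets out from 13 and returns at 15. Luche reduction (NaBH4, CeCl3·7H2O, MeOH) gives mainly the pseudo-equatorial alcohol cis to H5, methyl (1S,6S,8aR)-6-hydroxy-5-[(3S)-3-methylpent-4-en-1-yl]-1,2,3,4,6,7,8,8a-octahydronaphthalene-1-carboxylate F5. Hydroxyl-directed Simmons–Smith cyclopropanation (Et2Zn, CH2I2, CH2Cl2, −20 °C) places the methylene on the same face to give the cyclopropyl carbinol (methylene bridging C9 and C10 on the β face) F6. Dess–Martin oxidation gives the cyclopropyl ketone F7. Reductive opening with SmI2 in THF/HMPA with t-BuOH cleaves the cyclopropane bond aligned with the carbonyl, turning the bridging methylene into the C10 methyl; protonation at C9 then gives 15.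

Step 10 (the proposed new reaction). Copper hydride may reduce the perester directly, the perester may oxidise the phosphine, and tert-butoxy radicals may start allylic oxidation. The fallback is known chemistry; it sets out from 18 and returns at 19. Disiamylborane in THF at 0 °C hydroborates only the monosubstituted vinyl group; NaBO3·4H2O oxidation gives methyl (1S,4aR,5S,8aS)-5-[(3S)-5-hydroxy-3-methylpentyl]-1,4a-dimethyl-6-methylidenedecahydronaphthalene-1-carboxylate F8. Acetylation with Ac2O, pyridine and DMAP gives 19.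

**Further compounds**
F1 | step 4 | methyl (S)-1-methyl-3-(trimethylsilyloxy)cyclohex-2-ene-1-carboxylate | COC(=O)[C@@]1(C)CCCC(O[Si](C)(C)C)=C1
F2 | step 4 | methyl (1S,2R)-1-methyl-2-[(7S)-7-methyl-3-oxonon-8-en-1-yl]-3-oxocyclohexane-1-carboxylate | O=C1CCC[C@](C)(C(=O)OC)[C@H]1CCC(=O)CCC[C@H](C)C=C
F3 | step 4 | methyl (1S,8aS)-1-methyl-5-[(3S)-3-methylpent-4-en-1-yl]-6-oxo-1,2,3,4,6,7,8,8a-octahydronaphthalene-1-carboxylate | O=C1CC[C@H]2C(=C1CC[C@H](C)C=C)CCC[C@]2(C)C(=O)OC
F4 | step 4 | methyl (1S,4aS,5R,8aS)-1,4a-dimethyl-5-[(3S)-3-methylpent-4-en-1-yl]-6-oxodecahydronaphthalene-1-carboxylate | O=C1CC[C@H]2[C@](C)(CCC[C@]2(C)C(=O)OC)[C@H]1CC[C@H](C)C=C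
F5 | step 7 | methyl (1S,6S,8aR)-6-hydroxy-5-[(3S)-3-methylpent-4-en-1-yl]-1,2,3,4,6,7,8,8a-octahydronaphthalene-1-carboxylate | O[C@H]1CC[C@H]2C(=C1CC[C@H](C)C=C)CCC[C@@H]2C(=O)OC
F6 | step 7 | cyclopropyl carbinol: F5 with a β-methylene bridging C9 and C10 (labdane numbering) | O[C@H]1CC[C@H]2[C@@]3(CCC[C@@H]2C(=O)OC)C[C@@]13CC[C@H](C)C=C
F7 | step 7 | cyclopropyl ketone: C8 ketone of F6 | O=C1CC[C@H]2[C@@]3(CCC[C@@H]2C(=O)OC)C[C@@]13CC[C@H](C)C=C
F8 | step 10 | methyl (1S,4aR,5S,8aS)-5-[(3S)-5-hydroxy-3-methylpentyl]-1,4a-dimethyl-6-methylidenedecahydronaphthalene-1-carboxylate | C=C1CC[C@H]2[C@](C)(CCC[C@]2(C)C(=O)OC)[C@H]1CC[C@H](C)CCO
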